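The route cuts ring A from ring C at two bonds at once, O1–C8a and C4–C4a. These bonds sit on adjacent ring-A carbons, so ring A is brought in as a 3,5-dialkoxy-4-prenylbenzyne. Ring C is closed by a fluoride-triggered [4+2] annulation with the alkoxide of an enantiopure β-silyloxy ester that already carries C2 (S) and the chromene ring B. The alkoxide adds to C8a, the aryl anion at C4a acylates itself on the ester, and the C5 oxygen next to C4a dictates this orientation. The precursors are an ortho-silyl aryl triflate and an acyclic (S)-3-aryl-3-(trimethylsilyloxy)propanoate; neither contains ring C.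

Key step: step 13

Remark: flavanone numbering is used (O1, C2, C3, C4, C4a, C5 to C8, C8a); ring A is the benzo ring of the chromanone, ring C its pyranone ring, ring B the benzene ring of the chromenyl substituent; the target SMILES corresponds to (2S).

**Synthesis of the aryne precursor (ring A)**

Step 1
Reactants: 1 resorcinol
Product: 2 1,3-bis(methoxymethoxy)benzene
Conditions: NaH, MOMCl, DMF, 0 °C → rt
Reagents that add atoms: chloromethyl methyl ether, COCCl
Why: Williamson-type O-alkylation of the bis-phenoxide gives the bis-acetal, which later serves as protecting and ortho-directing group.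

Step 2
Reactants: 2 1,3-bis(methoxymethoxy)benzene; 3 prenyl bromide
Product: 5 1,3-bis(methoxymethoxy)-2-(3-methylbut-2-en-1-yl)benzene, via aryllithium 4 (not isolated)
Conditions: n-BuLi, THF, 0 °C; then CuI (10 mol%), 3, −78 °C → rt
Reagents that add atoms: none
Why: directed ortho-metalation occurs at C2 between the two cooperating OMOM groups, and the aryllithium, through its cuprate, is allylated at the primary carbon of prenyl bromide (SN2 allylation).

Step 3
Reactants: 5 1,3-bis(methoxymethoxy)-2-(3-methylbut-2-en-1-yl)benzene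
Product: 7 3,5-bis(methoxymethoxy)-4-(3-methylbut-2-en-1-yl)phenol, via pinacol boronate 6 (not isolated)
Conditions: [Ir(OMe)(cod)]2 (1.5 mol%), 4,4'-di-tert-butyl-2,2'-bipyridine (3 mol%), B2pin2 (0.55 equiv), THF, 80 °C; then aq. NaOH, H2O2, 0 °C → rt
Reagents that add atoms: hydrogen peroxide, OO
Why: sterically controlled iridium-catalysed C–H borylation (Hartwig–Miyaura type) should take the only arene C–H without an ortho substituent, para to the prenyl group, and basic peroxide oxidation of the C–B bond gives the phenol in the same flask.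

Step 4
Reactants: 7 3,5-bis(methoxymethoxy)-4-(3-methylbut-2-en-1-yl)phenol
Product: 8 2-bromo-3,5-bis(methoxymethoxy)-4-(3-methylbut-2-en-1-yl)phenol
Conditions: NBS (1.0 equiv), CH2Cl2, −78 °C
Reagents that add atoms: N-bromosuccinimide, O=C1CCC(=O)N1Br
Why: electrophilic aromatic bromination of a free phenol whose para position is blocked by prenyl and whose two ortho positions are equivalent, so one equivalent of NBS at low temperature should give a single monobromide.

Step 5
Reactants: 8 2-bromo-3,5-bis(methoxymethoxy)-4-(3-methylbut-2-en-1-yl)phenol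
Product: 11 3,5-bis(methoxymethoxy)-4-(3-methylbut-2-en-1-yl)-2-(trimethylsilyl)phenyl trifluoromethanesulfonate, via silyl ether 9 (not isolated), via lithium phenoxide 10 (not isolated)
Conditions: HMDS, THF, 65 °C, evaporate; n-BuLi, THF, −100 → −78 °C; Tf2O, −100 °C → rt
Reagents that add atoms: hexamethyldisilazane, C[Si](C)(C)N[Si](C)(C)C; trifluoromethanesulfonic anhydride, O=S(=O)(OS(=O)(=O)C(F)(F)F)C(F)(F)F
Why: bromine–lithium exchange on the O-silyl bromophenol triggers the retro-Brook 1,3 O-to-C silyl shift and the resulting phenoxide is triflated, the standard entry to Kobayashi aryne precursors.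

**Synthesis of the β-silyloxy ester (ring B and C2)**

Step 6
Reactants: 1 resorcinol; 12 3-methylbut-2-enoic acid
Product: 13 7-hydroxy-2,2-dimethylchroman-4-one
Conditions: MeSO3H/P2O5 (Eaton's reagent), 70 °C
Reagents that add atoms: none
Why: Friedel–Crafts acylation of resorcinol para to one hydroxyl followed by intramolecular oxa-Michael addition of the ortho hydroxyl gives the 7-hydroxychromanone regioselectively.

Step 7
Reactants: 13 7-hydroxy-2,2-dimethylchroman-4-one
Product: 15 2,2-dimethyl-2H-chromen-7-ol, via chromanediol 14 (not isolated)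
Conditions: LiAlH4, THF, 0 °C → rt; then PPTS (cat.), toluene, 80 °C
Reagents that add atoms: none
Why: hydride reduction gives a benzylic alcohol para to the phenol, which should dehydrate readily under mild acid catalysis (E1) to the 2H-chromene.

Step 8
Reactants: 15 2,2-dimethyl-2H-chromen-7-ol
Product: 16 7-hydroxy-2,2-dimethyl-2H-chromene-6-carbaldehyde
Conditions: MgCl2, Et3N, (CH2O)n, MeCN, reflux
Reagents that add atoms: paraformaldehyde (as formaldehyde), C=O
Why: Casnati–Skattebøl ortho-formylation through the magnesium phenoxide should place the formyl group at C6 (ortho to the hydroxyl, para to the ring oxygen, unhindered) and not at C8 between the two oxygens.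

Step 9
Reactants: 16 7-hydroxy-2,2-dimethyl-2H-chromene-6-carbaldehyde
Product: 17 7-(methoxymethoxy)-2,2-dimethyl-2H-chromene-6-carbaldehyde
Conditions: MOMCl, iPr2NEt, CH2Cl2, 0 → 40 °C
Reagents that add atoms: chloromethyl methyl ether, COCCl
Why: O-alkylation to the MOM ether masks the only acidic O–H that could otherwise capture the aryne in step 13.

Step 10
Reactants: 17 7-(methoxymethoxy)-2,2-dimethyl-2H-chromene-6-carbaldehyde; 18 ethyl diazoacetate
Product: 19 ethyl 3-[7-(methoxymethoxy)-2,2-dimethyl-2H-chromen-6-yl]-3-oxopropanoate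
Conditions: SnCl2 (10 mol%), CH2Cl2, rt
Reagents that add atoms: none
Why: Roskamp homologation, in which the Lewis-acid-activated aldehyde adds the diazo ester and a 1,2-hydride shift with loss of dinitrogen gives the β-keto ester.

Step 11
Reactants: 19 ethyl 3-[7-(methoxymethoxy)-2,2-dimethyl-2H-chromen-6-yl]-3-oxopropanoate
Product: 20 ethyl (3S)-3-hydroxy-3-[7-(methoxymethoxy)-2,2-dimethyl-2H-chromen-6-yl]propanoate
Conditions: RuCl(p-cymene)[(S,S)-TsDPEN] (1 mol%), HCO2H/Et3N (5:2), EtOAc, 30 °C
Reagents that add atoms: none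
Why: Noyori–Ikariya asymmetric transfer hydrogenation, in which the (S,S) catalyst should deliver hydride to the Re face of the aryl ketone (aryl oriented by the CH–π contact with p-cymene), sets C3 as (S) in the same sense as acetophenone gives (S)-1-phenylethanol and leaves the chromene alkene untouched.

Step 12
Reactants: 20 ethyl (3S)-3-hydroxy-3-[7-(methoxymethoxy)-2,2-dimethyl-2H-chromen-6-yl]propanoate
Product: 21 ethyl (3S)-3-[7-(methoxymethoxy)-2,2-dimethyl-2H-chromen-6-yl]-3-[(trimethylsilyl)oxy]propanoate
Conditions: TMSCl, Et3N, DMAP (cat.), CH2Cl2, 0 °C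
Reagents that add atoms: chlorotrimethylsilane, C[Si](C)(C)Cl
Why: silylation of the secondary alcohol gives an ether from which fluoride can later release the alkoxide without any proton source.

**Annulation and deprotection**

Step 13
Reactants: 21 ethyl (3S)-3-[7-(methoxymethoxy)-2,2-dimethyl-2H-chromen-6-yl]-3-[(trimethylsilyl)oxy]propanoate; 11 3,5-bis(methoxymethoxy)-4-(3-methylbut-2-en-1-yl)-2-(trimethylsilyl)phenyl trifluoromethanesulfonate
Product: 25 (2S)-5,7-bis(methoxymethoxy)-2-[7-(methoxymethoxy)-2,2-dimethyl-2H-chromen-6-yl]-6-(3-methylbut-2-en-1-yl)-2,3-dihydro-4H-chromen-4-one, via cesium alkoxide 22 (not isolated), via aryne 23 (not isolated), via aryl cesium adduct 24 (not isolated)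
Conditions: CsF (1.1 equiv), 18-crown-6 (1.1 equiv), THF, −20 °C → rt, slow addition of 11 (1.2 equiv)
Reagents that add atoms: none
Why: Proposed new method: fluoride removes the O-silyl group of 21 and the C-silyl group of 11 (with 1,2-loss of triflate), so alkoxide 22 and aryne 23 meet in an aprotic medium; 22 adds to 23 to give aryl anion 24, which attacks the tethered ester and expels ethoxide, and that ethoxide desilylates the next molecule of 21 or 11 and ends as ethoxytrimethylsilane, so about one equivalent of fluoride suffices and no alkoxide base should remain beside the product; the closest known reaction types are the aryne–salicylate annulation to xanthones, aryne insertion into carboxylic acid C–O bonds, the aryne acyl-alkylation of β-keto esters and the Parham cycloacylation. Ring C is the only ring closed, first by the intermolecular O1–C8a bond and then by 6-exo-trig acyl substitution that forms C4–C4a. No new stereocenter is formed: C2 (S), set in step 11, takes part in no bond made or broken and should be carried through unchanged. The selectivity needed is regiochemical, oxygen at C8a and not at C4a: the C5 OMOM group flanking C4a distorts the aryne and stabilises negative charge at C4a inductively, and C8a is the less hindered terminus, so both effects direct the nucleophile to C8a. Acylation of 24 should outrun protonation because no O–H or N–H donor is present and the ester is held in a six-membered transition state.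

Step 14
Reactants: 25 (2S)-5,7-bis(methoxymethoxy)-2-[7-(methoxymethoxy)-2,2-dimethyl-2H-chromen-6-yl]-6-(3-methylbut-2-en-1-yl)-2,3-dihydro-4H-chromen-4-one
Product: 26 target
Conditions: 3 M aq. HCl, MeOH/THF, 40 °C
Reagents that add atoms: none
Why: acid-catalysed transacetalisation to methanol removes the three MOM groups, while the prenyl group, the chromene and the C2 stereocenter (not involved) should survive the mild conditions.

**Compound list**

1 | resorcinol (benzene-1,3-diol) | Oc1cccc(O)c1 | starting material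
2 | 1,3-bis(methoxymethoxy)benzene | COCOc1cccc(OCOC)c1 | intermediate
3 | prenyl bromide (1-bromo-3-methylbut-2-ene) | CC(C)=CCBr | starting material
4 | [2,6-bis(methoxymethoxy)phenyl]lithium | COCOc1cccc(OCOC)c1[Li] | intermediate
5 | 1,3-bis(methoxymethoxy)-2-(3-methylbut-2-en-1-yl)benzene | COCOc1cccc(OCOC)c1CC=C(C)C | intermediate
6 | 2-[3,5-bis(methoxymethoxy)-4-(3-methylbut-2-en-1-yl)phenyl]-4,4,5,5-tetramethyl-1,3,2-dioxaborolane | COCOc1cc(B2OC(C)(C)C(C)(C)O2)cc(OCOC)c1CC=C(C)C | intermediate
7 | 3,5-bis(methoxymethoxy)-4-(3-methylbut-2-en-1-yl)phenol | COCOc1cc(O)cc(OCOC)c1CC=C(C)C | intermediate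
8 | 2-bromo-3,5-bis(methoxymethoxy)-4-(3-methylbut-2-en-1-yl)phenol | COCOc1cc(O)c(Br)c(OCOC)c1CC=C(C)C | intermediate
9 | [2-bromo-3,5-bis(methoxymethoxy)-4-(3-methylbut-2-en-1-yl)phenoxy]trimethylsilane | COCOc1cc(O[Si](C)(C)C)c(Br)c(OCOC)c1CC=C(C)C | intermediate
10 | lithium 3,5-bis(methoxymethoxy)-4-(3-methylbut-2-en-1-yl)-2-(trimethylsilyl)phenoxide | COCOc1cc([O-])c([Si](C)(C)C)c(OCOC)c1CC=C(C)C.[Li+] | intermediate
11 | 3,5-bis(methoxymethoxy)-4-(3-methylbut-2-en-1-yl)-2-(trimethylsilyl)phenyl trifluoromethanesulfonate | COCOc1cc(OS(=O)(=O)C(F)(F)F)c([Si](C)(C)C)c(OCOC)c1CC=C(C)C | intermediate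
12 | 3-methylbut-2-enoic acid | CC(C)=CC(=O)O | starting material
13 | 7-hydroxy-2,2-dimethylchroman-4-one | CC1(C)CC(=O)c2ccc(O)cc2O1 | intermediate
14 | 2,2-dimethylchromane-4,7-diol (racemic) | CC1(C)CC(O)c2ccc(O)cc2O1 | intermediate
15 | 2,2-dimethyl-2H-chromen-7-ol | CC1(C)C=Cc2ccc(O)cc2O1 | intermediate
16 | 7-hydroxy-2,2-dimethyl-2H-chromene-6-carbaldehyde | CC1(C)C=Cc2cc(C=O)c(O)cc2O1 | intermediate
17 | 7-(methoxymethoxy)-2,2-dimethyl-2H-chromene-6-carbaldehyde | COCOc1cc2OC(C)(C)C=Cc2cc1C=O | intermediate
18 | ethyl diazoacetate | CCOC(=O)C=[N+]=[N-] | starting material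
19 | ethyl 3-[7-(methoxymethoxy)-2,2-dimethyl-2H-chromen-6-yl]-3-oxopropanoate | CCOC(=O)CC(=O)c1cc2C=CC(C)(C)Oc2cc1OCOC | intermediate
20 | ethyl (3S)-3-hydroxy-3-[7-(methoxymethoxy)-2,2-dimethyl-2H-chromen-6-yl]propanoate | CCOC(=O)C[C@@H](c1cc2C=CC(C)(C)Oc2cc1OCOC)O | intermediate
21 | ethyl (3S)-3-[7-(methoxymethoxy)-2,2-dimethyl-2H-chromen-6-yl]-3-[(trimethylsilyl)oxy]propanoate | CCOC(=O)C[C@@H](c1cc2C=CC(C)(C)Oc2cc1OCOC)O[Si](C)(C)C | intermediate
22 | cesium (1S)-3-ethoxy-1-[7-(methoxymethoxy)-2,2-dimethyl-2H-chromen-6-yl]-3-oxopropan-1-olate | CCOC(=O)C[C@@H](c1cc2C=CC(C)(C)Oc2cc1OCOC)[O-].[Cs+] | intermediate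
23 | 3,5-bis(methoxymethoxy)-4-(3-methylbut-2-en-1-yl)benzyne | CC(C)=CCC1=C(OCOC)C#CC=C1OCOC | intermediate
24 | cesium 2-{[(1S)-3-ethoxy-1-[7-(methoxymethoxy)-2,2-dimethyl-2H-chromen-6-yl]-3-oxopropyl]oxy}-4,6-bis(methoxymethoxy)-5-(3-methylbut-2-en-1-yl)benzen-1-ide | CCOC(=O)C[C@@H](c1cc2C=CC(C)(C)Oc2cc1OCOC)Oc1cc(OCOC)c(CC=C(C)C)c(OCOC)[c-]1.[Cs+] | intermediate
25 | (2S)-5,7-bis(methoxymethoxy)-2-[7-(methoxymethoxy)-2,2-dimethyl-2H-chromen-6-yl]-6-(3-methylbut-2-en-1-yl)-2,3-dihydro-4H-chromen-4-one | CC(C)=CCc1c(OCOC)cc2c(c1OCOC)C(=O)C[C@@H](c1cc3c(cc1OCOC)OC(C)(C)C=C3)O2 | intermediate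
26 | (2S)-5,7-dihydroxy-2-(7-hydroxy-2,2-dimethyl-2H-chromen-6-yl)-6-(3-methylbut-2-en-1-yl)-2,3-dihydro-4H-chromen-4-one | CC(C)=CCc1c(O)cc2c(c1O)C(=O)C[C@@H](c1cc3c(cc1O)OC(C)(C)C=C3)O2 | target

Total step count: 14. Longest linear sequence: 9 steps (steps 6 to 14, from resorcinol); the aryne branch (steps 1 to 5) joins at step 13.

**Steps most likely to fail**

1. Step 13 (Proposed new method). The aryl anion may be protonated before it acylates, giving only O-arylation. Ethoxide or fluoride may compete with the alkoxide for the aryne. The free alkoxide may undergo retro-aldol cleavage or β-elimination. Base-mediated reversible opening of ring C may erode the C2 configuration. The fallback uses known chemistry, sets out from 19 and 8 and comes back at 25. Transfer hydrogenation of 19 with RuCl(p-cymene)[(R,R)-TsDPEN] should give the enantiomeric alcohol ethyl (3R)-3-hydroxy-3-[7-(methoxymethoxy)-2,2-dimethyl-2H-chromen-6-yl]propanoate F1. Mitsunobu etherification of F1 with bromophenol 8 (PPh3, DIAD, toluene, 0 °C) should proceed with inversion to ethyl (3S)-3-[2-bromo-3,5-bis(methoxymethoxy)-4-(3-methylbut-2-en-1-yl)phenoxy]-3-[7-(methoxymethoxy)-2,2-dimethyl-2H-chromen-6-yl]propanoate F2. Parham cycloacylation of F2 (t-BuLi, THF, −100 °C; bromine–lithium exchange, then attack of the aryllithium on the ester) should close ring C to 25.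

2. Step 14. Acid may cyclise the prenyl group onto a freed flanking phenol, add methanol across the chromene double bond, or erode C2 through reversible ionisation of the benzylic C2–O1 bond. The fallback sets out from 25 and comes back at 26. It exchanges the acetals for silyl ethers under buffered aprotic conditions (TMSOTf, 2,2'-bipyridyl, CH2Cl2, 0 °C) to give the tris-silyl ether (2S)-2-[2,2-dimethyl-7-(trimethylsilyloxy)-2H-chromen-6-yl]-6-(3-methylbut-2-en-1-yl)-5,7-bis(trimethylsilyloxy)-2,3-dihydro-4H-chromen-4-one F3. F3 is then solvolysed at neutral pH (aqueous methanol with pH 7 phosphate buffer, 0 °C) to 26 without exposure to Brønsted acid.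

3. Step 10. Addition of the diazo ester to the deactivated, electron-rich ortho-alkoxy aldehyde may be sluggish, and aryl migration may compete with the hydride shift. The fallback sets out from 17 and comes back at 19. Aldol addition of the lithium enolate of ethyl acetate (LiN(iPr)2, EtOAc, THF, −78 °C) should give racemic ethyl 3-hydroxy-3-[7-(methoxymethoxy)-2,2-dimethyl-2H-chromen-6-yl]propanoate F4. Oxidation of the benzylic alcohol of F4 (MnO2, CH2Cl2, rt) should give 19.

Further compounds
F1 | step 13 | ethyl (3R)-3-hydroxy-3-[7-(methoxymethoxy)-2,2-dimethyl-2H-chromen-6-yl]propanoate | CCOC(=O)C[C@H](c1cc2C=CC(C)(C)Oc2cc1OCOC)O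
F2 | step 13 | ethyl (3S)-3-[2-bromo-3,5-bis(methoxymethoxy)-4-(3-methylbut-2-en-1-yl)phenoxy]-3-[7-(methoxymethoxy)-2,2-dimethyl-2H-chromen-6-yl]propanoate | CCOC(=O)C[C@@H](c1cc2C=CC(C)(C)Oc2cc1OCOC)Oc1cc(OCOC)c(CC=C(C)C)c(OCOC)c1Br
F3 | step 14 | (2S)-2-[2,2-dimethyl-7-(trimethylsilyloxy)-2H-chromen-6-yl]-6-(3-methylbut-2-en-1-yl)-5,7-bis(trimethylsilyloxy)-2,3-dihydro-4H-chromen-4-one | CC(C)=CCc1c(O[Si](C)(C)C)cc2c(c1O[Si](C)(C)C)C(=O)C[C@@H](c1cc3c(cc1O[Si](C)(C)C)OC(C)(C)C=C3)O2
F4 | step 10 | ethyl 3-hydroxy-3-[7-(methoxymethoxy)-2,2-dimethyl-2H-chromen-6-yl]propanoate (racemic) | CCOC(=O)CC(O)c1cc2C=CC(C)(C)Oc2cc1OCOC
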